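**Retrosynthetic overview**
- Ring A is numbered C1 (aryloxy carbon), C2 (methoxy carbon), C3-Br, C4-H, C5-Br, C6-Br. Ring B is the 2-bromophenyl group.
- Governing feature: C3 and C5 lie ortho and para to the C2 oxygen and can be filled by phenol bromination. C6-Br is meta to that oxygen and is addressed only by the weak aryloxy donor, which points equally at C4. In a 2-aryloxycyclohex-2-enone whose C=O is the future C2, C6 is instead the nucleophilic β-carbon of an enol ether.
- Disconnections, in order: O-CH3; then C6-Br, C3-Br and C5-Br together with the aromaticity of ring A (one brominative aromatization); then C1-O(aryl) by opening 2,3-epoxycyclohexanone with 2-bromophenol; then the epoxide oxygen from cyclohexenone.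
- Ring order: no ring is constructed. Ring B is bought aromatic, and ring A is bought as cyclohexenone, substituted while partly saturated and aromatized late.

Key step: step 3

Remark: the target has no stereocentre. The epoxy ketone, the hydroxy ketone and the α'-bromo enone on the way are racemates whose stereocentres are erased.

**Step 1**
Reactants: 1 cyclohex-2-en-1-one
Product: 2 (±)-7-oxabicyclo[4.1.0]heptan-2-one (2,3-epoxycyclohexanone)
Conditions: 30% aq H2O2 (1.5 equiv), NaOH (0.1 equiv), MeOH, 0 to 10 °C
Reagents that add atoms: hydrogen peroxide, OO
Why: Weitz–Scheffer nucleophilic epoxidation, in which hydroperoxide adds to C3 of the enone and the enolate closes on oxygen with loss of hydroxide; the two new stereocentres are locked cis by the three-membered ring and form as a racemate, which does not matter because step 2 erases both.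

**Step 2**
Reactants: 2 (±)-7-oxabicyclo[4.1.0]heptan-2-one; 3 2-bromophenol
Product: 5 2-(2-bromophenoxy)cyclohex-2-en-1-one, via hydroxy ketone 4 (not isolated)
Conditions: 3 (1.1 equiv), KOtBu (0.2 equiv), THF–DMPU 4:1, reflux
Reagents that add atoms: none
Why: The phenoxide opens the epoxy ketone by SN2 attack at C2, the carbon activated by the neighbouring carbonyl (inversion gives trans-4), and E1cB loss of water from 4 gives the conjugated enone and regenerates base, which is the established conversion of α,β-epoxy ketones and phenols into 2-aryloxy enones.

**Step 3**
Reactants: 5 2-(2-bromophenoxy)cyclohex-2-en-1-one; 6 bromine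
Product: 11 3,4,6-tribromo-2-(2-bromophenoxy)phenol, via vinyl bromide 7 (not isolated), via alpha'-bromo enone 8 (not isolated), via monobromophenol 9 (not isolated), via dibromophenol 10 (not isolated)
Conditions: Br2 (4.0 equiv in three charges: 1.0 equiv, 0 °C; 1.0 equiv, 23 °C then 70 °C until HBr evolution ends; 2.0 equiv, 0 to 23 °C), anhydrous ClCH2CH2Cl, dark, no Lewis acid
Reagents that add atoms: bromine 6, BrBr
Why: Bromine attacks the aryl enol ether of 5 at its β-carbon (enone C3, ring A C6) and the resulting α-bromo ether loses HBr to give 7, the known C3 halogenation of diosphenol ethers. The HBr released catalyses enolization of 7 toward enone C6 (ring A C3), the second equivalent gives 8, and on warming 8 loses HBr and tautomerizes to phenol 9, as in the classical brominative aromatization of cyclohexenones. The free hydroxyl of 9 then directs the last two equivalents by electrophilic aromatic substitution to its open para carbon (ring A C5, giving 10) and ortho carbon (ring A C3, giving 11), and whichever site reacts first the outcome is the same. No ring is closed, since the purchased carbocycle is only aromatized, and no stereocentre remains, the one in 8 being erased on aromatization. Site selectivity rests on ring A C4 (enone C5) being the only ring carbon that is never enol-ether β, α', γ, ortho or para to the C2 oxygen, so even enolization of 7 toward its γ-carbon or double α'-bromination converges on the same pattern. Chemoselectivity over ring B rests on a bromine-deactivated diaryl ether reacting far more slowly with uncatalysed Br2 than an enol ether, an enol or a phenol, and it is safeguarded by dosing exactly four equivalents in charges and by an anhydrous, non-nucleophilic solvent that protects the enol ether from solvolysis.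

**Step 4**
Reactants: 11 3,4,6-tribromo-2-(2-bromophenoxy)phenol
Product: 12 1,2,5-tribromo-3-(2-bromophenoxy)-4-methoxybenzene (target)
Conditions: MeI (1.5 equiv), K2CO3 (2 equiv), acetone, 40 °C
Reagents that add atoms: iodomethane, CI
Why: Williamson ether synthesis, in which the acidic tribromophenol is fully ionized by carbonate and the small electrophile reaches the doubly ortho-flanked phenoxide oxygen, while the aryl bromides and the diaryl ether are inert.

**Compound list**
1 | cyclohex-2-en-1-one | O=C1C=CCCC1 | starting material
2 | (±)-7-oxabicyclo[4.1.0]heptan-2-one, cis-fused, one enantiomer drawn | O=C1CCC[C@@H]2O[C@H]12 | intermediate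
3 | 2-bromophenol | Oc1ccccc1Br | starting material
4 | (±)-trans-2-(2-bromophenoxy)-3-hydroxycyclohexan-1-one, one enantiomer drawn | O=C1CCC[C@H](O)[C@H]1Oc1ccccc1Br | intermediate (not isolated)
5 | 2-(2-bromophenoxy)cyclohex-2-en-1-one | O=C1CCCC=C1Oc1ccccc1Br | intermediate
6 | bromine | BrBr | starting material
7 | 3-bromo-2-(2-bromophenoxy)cyclohex-2-en-1-one | O=C1CCCC(Br)=C1Oc1ccccc1Br | intermediate (not isolated)
8 | (±)-3,6-dibromo-2-(2-bromophenoxy)cyclohex-2-en-1-one | O=C1C(Br)CCC(Br)=C1Oc1ccccc1Br | intermediate (not isolated)
9 | 3-bromo-2-(2-bromophenoxy)phenol | Oc1cccc(Br)c1Oc1ccccc1Br | intermediate (not isolated)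
10 | 3,4-dibromo-2-(2-bromophenoxy)phenol | Oc1ccc(Br)c(Br)c1Oc1ccccc1Br | intermediate (not isolated)
11 | 3,4,6-tribromo-2-(2-bromophenoxy)phenol | Oc1c(Br)cc(Br)c(Br)c1Oc1ccccc1Br | intermediate
12 | 1,2,5-tribromo-3-(2-bromophenoxy)-4-methoxybenzene | COc1c(Br)cc(Br)c(Br)c1Oc1ccccc1Br | target

Total step count: 4
Longest linear sequence: 4 steps (1 → 2 → 5 → 11 → 12)

**Steps most likely to fail**

1. **Step 3.**
   - Risk: loss of HBr from the α'-bromo ketone may lag behind bromine uptake. Unconsumed bromine could then spill onto the para position of ring B or onto ring A C4. The HBr-rich medium may also cleave the enol-ether C–O bond before ring A is aromatic.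
   - Fallback: this sets out from 5 and returns at 11. It separates the events and replaces the halogenative dehydrogenation with a selenoxide elimination.
   - Compound 5 is treated with Br2 (1 equiv) in CH2Cl2 at 0 °C and then Et3N, and 7 is isolated.
   - Kinetic α'-deprotonation of 7 (LDA, THF, −78 °C) and trapping with PhSeCl should give 3-bromo-2-(2-bromophenoxy)-6-(phenylselanyl)cyclohex-2-en-1-one F1.
   - Oxidation with mCPBA (1 equiv, CH2Cl2, −78 °C) and warming triggers syn elimination. The resulting dienone tautomerizes to 9, which is isolated.
   - NBS (2 equiv, MeCN, 0 °C) then fills the para and ortho carbons of the pure phenol to give 11.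

2. **Step 2.**
   - Risk: base-induced isomerization and self-condensation of the epoxy ketone may outrun attack by the hindered, weakly nucleophilic ortho-bromophenoxide, or the dehydration may stall.
   - Fallback: this sets out from 1 and 3, returns at 5, and bypasses the epoxide. The C–O bond is made by cross-coupling at an sp2 carbon.
   - α-Iodination of 1 (I2, pyridine, CH2Cl2, 0 to 23 °C, an addition–elimination sequence) should give 2-iodocyclohex-2-en-1-one F2.
   - Ullmann-type vinylic C–O coupling of F2 with 3 (CuI 10 mol %, N,N-dimethylglycine, Cs2CO3, dioxane, 70 °C) should give 5. The vinyl iodide should engage copper faster than the aryl bromide.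

3. **Step 1.**
   - Risk: the small, volatile, water-soluble product may be lost on aqueous work-up, and base-induced ring opening or over-oxidation may occur in alkaline peroxide.
   - Fallback: this sets out from 1 and returns at 2. It replaces nucleophilic epoxidation with hydroxyl-directed electrophilic epoxidation.
   - Luche reduction of 1 (NaBH4, CeCl3·7H2O, MeOH, 0 °C) should give cyclohex-2-en-1-ol F3.
   - Treatment with mCPBA (CH2Cl2, 0 °C) should deliver oxygen syn to the hydroxyl and give cis-2,3-epoxycyclohexan-1-ol F4.
   - Dess–Martin periodinane (CH2Cl2, 23 °C) then oxidizes the carbinol under non-basic, non-aqueous conditions to give 2.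

**Further compounds**
F1 | step 3 | (±)-3-bromo-2-(2-bromophenoxy)-6-(phenylselanyl)cyclohex-2-en-1-one | O=C1C([Se]c2ccccc2)CCC(Br)=C1Oc1ccccc1Br
F2 | step 2 | 2-iodocyclohex-2-en-1-one | O=C1CCCC=C1I
F3 | step 1 | (±)-cyclohex-2-en-1-ol | OC1CCCC=C1
F4 | step 1 | (±)-cis-2,3-epoxycyclohexan-1-ol (hydroxyl syn to the epoxide oxygen, one enantiomer drawn) | O[C@@H]1CCC[C@@H]2O[C@H]12
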